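**Plan**
1. Rings are lettered A (2,4,6-trihydroxyphenoxy end) to K (3,4,5-trihydroxyphenyl end); carbon 1 of each ring is the carbon whose ether oxygen points toward ring A (for ring A, the carbon bearing its only ether oxygen). Rings C, E, G and I share one pattern: aryl ether oxygens on the neighbouring carbons 1 and 6, hydrogen on carbon 2, hydroxyls on carbons 3 to 5.
2. Retrosynthesis: after global O-demethylation, each of these four rings is cut at its 2–3 and 1–6 bonds. Carbons 1 and 2 become an aryl ethynyl ether already bonded to the ring on the A side; carbons 3 to 6 become a squaric-acid-derived cyclobutenone already bonded to the ring on the K side. The end ethers J–O–K and A–O–B are cut as copper-mediated O-arylations.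
3. Forward: J–K phenol, then its cyclobutenone, then ring I (tetramer), ring G (hexamer) and ring E (octamer) with one reusable ynol ether that serves as rings H, F and D. Ring C is closed last with an A–B ynol ether (undecamer), followed by demethylation.
4. Each growth cycle is: methylate the new phenol, hydrogenolyse the terminal benzyl ether, attach the squarate as its ester chloride (direct exchange of a squarate methoxy for an aryloxy group is uphill), reduce one carbonyl, methylate.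
5. Stereochemistry: the target is achiral. The only stereocentres on the way are the racemic carbon 4 of the cyclobutenones and the sp3 carbons of the pericyclic intermediates, all erased on aromatisation.

Key step: step 11

Assumption: squaric acid dichloride is taken as a purchasable reagent (otherwise one step from squaric acid with oxalyl chloride and catalytic DMF).

Conventions for names:
- "J–K aryl" = 3,5-dimethoxy-4-(3,4,5-trimethoxyphenoxy)phenyl.
- "H–K aryl" = 3,5-dimethoxy-4-[3,4,5-trimethoxy-2-(J–K aryloxy)phenoxy]phenyl.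
- "F–K aryl" and "D–K aryl" are built the same way from H–K aryl and F–K aryl.
- "ring H aryl" = 4-(benzyloxy)-2,6-dimethoxyphenyl (it also supplies rings F and D).
- "A–B aryl" = 2,6-dimethoxy-4-(2,4,6-trimethoxyphenoxy)phenyl.

**Route**

Step 1
Reactants: 1 syringaldehyde (4-hydroxy-3,5-dimethoxybenzaldehyde); 2 (3,4,5-trimethoxyphenyl)boronic acid
Product: 3 3,5-dimethoxy-4-(3,4,5-trimethoxyphenoxy)benzaldehyde (J–K aldehyde)
Conditions: Cu(OAc)2 (20 mol %), pyridine, 4 Å MS, CH2Cl2, O2 (1 atm), rt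
Reagents that add atoms: none
Why: Chan–Lam oxidative O-arylation works at room temperature with doubly ortho-substituted phenols and tolerates the aldehyde, so the crowded oxygen on carbon 4 of ring J is joined to the unhindered carbon 1 of ring K supplied by the boronic acid.

Step 2
Reactants: 3 J–K aldehyde
Product: 5 3,5-dimethoxy-4-(3,4,5-trimethoxyphenoxy)phenol (J–K phenol), via aryl formate 4 (not isolated)
Conditions: mCPBA, CH2Cl2, 0 °C to rt; then Et3N (cat.), MeOH, rt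
Reagents that add atoms: 3-chloroperoxybenzoic acid (mCPBA), OOC(=O)c1cccc(Cl)c1
Why: Baeyer–Villiger (Dakin-type) oxidation, in which the electron-rich ring with its para aryloxy group migrates to oxygen in preference to hydrogen, and amine-catalysed methanolysis of formate 4 frees the phenol on carbon 1 of ring J.

Step 3
Reactants: 6 3,4-dichlorocyclobut-3-ene-1,2-dione (squaric acid dichloride)
Product: 7 3-chloro-4-methoxycyclobut-3-ene-1,2-dione
Conditions: MeOH (1.0 equiv), CH2Cl2, −20 °C to rt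
Reagents that add atoms: methanol, CO
Why: Alcoholysis of a vinylogous acid chloride; the first methoxy group donates into the dione and slows a second substitution, so one equivalent of methanol should stop at the ester chloride.

Step 4
Reactants: 5 J–K phenol; 7 3-chloro-4-methoxycyclobut-3-ene-1,2-dione
Product: 8 3-methoxy-4-(J–K aryloxy)cyclobut-3-ene-1,2-dione
Conditions: i-Pr2NEt, CH2Cl2, −78 to 0 °C
Reagents that add atoms: none
Why: Addition–elimination (vinylogous acylation) of the phenol at the chlorine-bearing carbon, where chloride leaves far more readily than methoxide, which avoids the unfavourable exchange of a squarate methoxy group for an aryloxy group.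

Step 5
Reactants: 8 J–K aryl methyl squarate
Product: 9 racemic 4-hydroxy-3-methoxy-2-(J–K aryloxy)cyclobut-2-en-1-one
Conditions: LiAlH(Ot-Bu)3, THF, −78 °C; then H2O
Reagents that add atoms: none
Why: 1,2-Reduction of a squarate ester by a bulky alkoxyaluminium hydride; the carbonyl conjugated with the weakly donating aryloxy oxygen, which is the one next to the methoxy-bearing carbon, is the more electrophilic, so the hydroxyl should end up beside C–OMe, and the new centre is racemic and is erased in step 11.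

Step 6
Reactants: 9 hydroxycyclobutenone
Product: 10 racemic 3,4-dimethoxy-2-(J–K aryloxy)cyclobut-2-en-1-one
Conditions: MeI, Ag2O, 4 Å MS, CH2Cl2, rt, dark
Reagents that add atoms: iodomethane, CI
Why: Purdie methylation is neutral, so the secondary hydroxyl is capped without acid-induced loss of methanol or base-induced opening of the strained ring.

Step 7
Reactants: 11 2,6-dimethoxy-1,4-benzoquinone
Product: 12 2,6-dimethoxybenzene-1,4-diol
Conditions: H2 (1 atm), Pd/C, EtOAc, rt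
Reagents that add atoms: none
Why: Catalytic hydrogenation reduces the quinone cleanly to the hydroquinone and leaves no reagent residue before the air-sensitive diol is alkylated.

Step 8
Reactants: 12 2,6-dimethoxybenzene-1,4-diol
Product: 13 4-(benzyloxy)-2,6-dimethoxyphenol
Conditions: BnBr (1.0 equiv), K2CO3, acetone, rt, argon
Reagents that add atoms: benzyl bromide, BrCc1ccccc1
Why: Williamson etherification under weak base; the 4-hydroxyl, flanked by hydrogens and acidified by two meta methoxy groups, should be alkylated in preference to the 1-hydroxyl, which is shielded by two ortho methoxy groups.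

Step 9
Reactants: 13 4-(benzyloxy)-2,6-dimethoxyphenol; 14 trichloroethylene
Product: 15 5-(benzyloxy)-2-{[(E)-1,2-dichloroethenyl]oxy}-1,3-dimethoxybenzene
Conditions: K2CO3, DMF, 70 °C
Reagents that add atoms: none
Why: Base-mediated vinylation of a phenol with trichloroethylene; dichloroacetylene formed in solution takes up the phenoxide by anti addition and gives the E-dichlorovinyl ether.

Step 10
Reactants: 15 dichlorovinyl ether
Product: 18 5-(benzyloxy)-2-(ethynyloxy)-1,3-dimethoxybenzene (ring H ynol ether), via chloroethynyl ether 16 (not isolated), via lithium acetylide 17 (not isolated)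
Conditions: n-BuLi (2.1 equiv), THF, −78 to −40 °C; then MeOH, −78 °C
Reagents that add atoms: none
Why: Elimination followed by chlorine–lithium exchange; n-BuLi removes HCl to give chloroalkyne 16, exchanges the remaining chlorine to give 17, and protonation delivers the terminal ynol ether, which is used without storage.

Step 11
Reactants: 10 racemic 3,4-dimethoxy-2-(J–K aryloxy)cyclobut-2-en-1-one; 18 ring H ynol ether
Product: 23 5-(ring H aryloxy)-2,3-dimethoxy-4-(J–K aryloxy)phenol (H–I–J–K tetramer; free hydroxyl on carbon 3 of ring I; benzyl ether on carbon 1 of ring H), via vinylketene 19 (not isolated), via cyclobutenone adduct 20 (not isolated), via dienylketene 21 (not isolated), via cyclohexadienone 22 (not isolated)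
Conditions: toluene, 80 then 110 °C, argon (18 in 1.5-fold excess)
Reagents that add atoms: none
Why: Heating opens cyclobutenone 10 in a conrotatory four-electron electrocyclic reaction (the methoxy group on the sp3 carbon turning outward) to the aryloxy(vinyl)ketene 19, whose ketene C=C bond undergoes [2+2] cycloaddition with ynol ether 18 to form the 2–3 and 1–6 bonds of ring I in cyclobutenone 20. A second four-electron opening gives dienylketene 21, and a thermal six-electron disrotatory electrocyclisation (the ketene carbon, which becomes carbon 3 of ring I, onto the methoxy-bearing terminus, which becomes carbon 4) closes ring I as dienone 22, which enolises to phenol 23. The closest known reaction is the Danheiser benzannulation of cyclobutenone-derived vinylketenes with alkoxyalkynes. The step needs regiocontrol in the cycloaddition, and the oxygen-polarised alkyne secures it: its hydrogen-bearing, nucleophilic carbon bonds to the electrophilic ketene carbon, so hydrogen ends on carbon 2 of ring I, between the hydroxyl on carbon 3 and the ether on carbon 1. The methyl cap on the sp3 oxygen keeps the vinylketene from lactonising to a furanone, an aryl ynol ether cannot fragment by retro-ene loss of an alkene, and no stereocentre is created because the racemic centre of 10 is lost on aromatisation. Both crowded diaryl ether oxygens are in place before the arene exists, and the hydroxyl on carbon 3 of ring I emerges as the only free one.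

Step 12
Reactants: 23 tetramer phenol (free hydroxyl on carbon 3 of ring I)
Product: 24 benzyl H–K aryl ether (permethylated H–I–J–K tetramer with the benzyl ether on carbon 1 of ring H)
Conditions: MeI, K2CO3, acetone, 50 °C
Reagents that add atoms: iodomethane, CI
Why: Williamson O-methylation of the only free phenol, so that the next hydrogenolysis uncovers a single hydroxyl.

Step 13
Reactants: 24 benzyl H–K aryl ether
Product: 25 H–K phenol (free hydroxyl on carbon 1 of ring H)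
Conditions: H2 (1 atm), Pd/C, EtOAc–MeOH, rt
Reagents that add atoms: none
Why: Catalytic hydrogenolysis cleaves the benzyl ether selectively; methyl and diaryl ethers are inert.

Step 14
Reactants: 25 H–K phenol; 7 3-chloro-4-methoxycyclobut-3-ene-1,2-dione
Product: 26 3-methoxy-4-(H–K aryloxy)cyclobut-3-ene-1,2-dione
Conditions: i-Pr2NEt, CH2Cl2, −78 to 0 °C
Reagents that add atoms: none
Why: Addition–elimination at the vinylogous acid chloride, as in step 4, on the unhindered phenol of ring H.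

Step 15
Reactants: 26 H–K aryl methyl squarate
Product: 27 racemic 4-hydroxy-3-methoxy-2-(H–K aryloxy)cyclobut-2-en-1-one
Conditions: LiAlH(Ot-Bu)3, THF, −78 °C; then H2O
Reagents that add atoms: none
Why: Regioselective 1,2-reduction of the squarate carbonyl conjugated with the aryloxy oxygen, as in step 5; the new centre is racemic and is erased in step 17.

Step 16
Reactants: 27 hydroxycyclobutenone
Product: 28 racemic 3,4-dimethoxy-2-(H–K aryloxy)cyclobut-2-en-1-one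
Conditions: MeI, Ag2O, 4 Å MS, CH2Cl2, rt, dark
Reagents that add atoms: iodomethane, CI
Why: Neutral Purdie methylation caps the secondary hydroxyl on the sp3 ring carbon, as in step 6.

Step 17
Reactants: 28 H–K cyclobutenone; 18 ring H ynol ether
Product: 33 5-(ring H aryloxy)-2,3-dimethoxy-4-(H–K aryloxy)phenol (F–K hexamer; free hydroxyl on carbon 3 of ring G; benzyl ether on carbon 1 of ring F), via vinylketene 29 (not isolated), via cyclobutenone adduct 30 (not isolated), via dienylketene 31 (not isolated), via cyclohexadienone 32 (not isolated)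
Conditions: toluene, 80 then 110 °C, argon
Reagents that add atoms: none
Why: Danheiser-type benzannulation as in step 11: ring opening to vinylketene 29, regioselective [2+2] cycloaddition with the ynol ether, second opening and six-electron closure should build ring G with hydrogen on its carbon 2 and a free hydroxyl on its carbon 3.

Step 18
Reactants: 33 hexamer phenol (free hydroxyl on carbon 3 of ring G)
Product: 34 benzyl F–K aryl ether
Conditions: MeI, K2CO3, acetone, 50 °C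
Reagents that add atoms: iodomethane, CI
Why: Williamson O-methylation of the single free phenol.

Step 19
Reactants: 34 benzyl F–K aryl ether
Product: 35 F–K phenol (free hydroxyl on carbon 1 of ring F)
Conditions: H2 (1 atm), Pd/C, EtOAc–MeOH, rt
Reagents that add atoms: none
Why: Hydrogenolysis of the benzyl ether leaves methyl and diaryl ethers untouched.

Step 20
Reactants: 35 F–K phenol; 7 3-chloro-4-methoxycyclobut-3-ene-1,2-dione
Product: 36 3-methoxy-4-(F–K aryloxy)cyclobut-3-ene-1,2-dione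
Conditions: i-Pr2NEt, CH2Cl2, −78 to 0 °C
Reagents that add atoms: none
Why: Addition–elimination at the vinylogous acid chloride, as in step 4.

Step 21
Reactants: 36 F–K aryl methyl squarate
Product: 37 racemic 4-hydroxy-3-methoxy-2-(F–K aryloxy)cyclobut-2-en-1-one
Conditions: LiAlH(Ot-Bu)3, THF, −78 °C; then H2O
Reagents that add atoms: none
Why: Regioselective 1,2-reduction of the carbonyl conjugated with the aryloxy oxygen, as in step 5; the racemic centre is erased in step 23.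

Step 22
Reactants: 37 hydroxycyclobutenone
Product: 38 racemic 3,4-dimethoxy-2-(F–K aryloxy)cyclobut-2-en-1-one
Conditions: MeI, Ag2O, 4 Å MS, CH2Cl2, rt, dark
Reagents that add atoms: iodomethane, CI
Why: Neutral Purdie methylation, as in step 6.

Step 23
Reactants: 38 F–K cyclobutenone; 18 ring H ynol ether
Product: 43 5-(ring H aryloxy)-2,3-dimethoxy-4-(F–K aryloxy)phenol (D–K octamer; free hydroxyl on carbon 3 of ring E; benzyl ether on carbon 1 of ring D), via vinylketene 39 (not isolated), via cyclobutenone adduct 40 (not isolated), via dienylketene 41 (not isolated), via cyclohexadienone 42 (not isolated)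
Conditions: toluene, 80 then 110 °C, argon
Reagents that add atoms: none
Why: Danheiser-type benzannulation as in step 11, here building ring E with hydrogen on its carbon 2 and a free hydroxyl on its carbon 3 under the same polarity control.

Step 24
Reactants: 43 octamer phenol (free hydroxyl on carbon 3 of ring E)
Product: 44 benzyl D–K aryl ether
Conditions: MeI, K2CO3, acetone, 50 °C
Reagents that add atoms: iodomethane, CI
Why: Williamson O-methylation of the single free phenol.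

Step 25
Reactants: 44 benzyl D–K aryl ether
Product: 45 D–K phenol (free hydroxyl on carbon 1 of ring D)
Conditions: H2 (1 atm), Pd/C, EtOAc–MeOH, rt
Reagents that add atoms: none
Why: Hydrogenolysis of the benzyl ether leaves methyl and diaryl ethers untouched.

Step 26
Reactants: 45 D–K phenol; 7 3-chloro-4-methoxycyclobut-3-ene-1,2-dione
Product: 46 3-methoxy-4-(D–K aryloxy)cyclobut-3-ene-1,2-dione
Conditions: i-Pr2NEt, CH2Cl2, −78 to 0 °C
Reagents that add atoms: none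
Why: Addition–elimination at the vinylogous acid chloride, as in step 4.

Step 27
Reactants: 46 D–K aryl methyl squarate
Product: 47 racemic 4-hydroxy-3-methoxy-2-(D–K aryloxy)cyclobut-2-en-1-one
Conditions: LiAlH(Ot-Bu)3, THF, −78 °C; then H2O
Reagents that add atoms: none
Why: Regioselective 1,2-reduction of the carbonyl conjugated with the aryloxy oxygen, as in step 5; the racemic centre is erased in step 34.

Step 28
Reactants: 47 hydroxycyclobutenone
Product: 48 racemic 3,4-dimethoxy-2-(D–K aryloxy)cyclobut-2-en-1-one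
Conditions: MeI, Ag2O, 4 Å MS, CH2Cl2, rt, dark
Reagents that add atoms: iodomethane, CI
Why: Neutral Purdie methylation, as in step 6.

Step 29
Reactants: 49 4-bromo-2,6-dimethoxyphenol
Product: 50 2-(benzyloxy)-5-bromo-1,3-dimethoxybenzene
Conditions: BnBr, K2CO3, DMF, rt
Reagents that add atoms: benzyl bromide, BrCc1ccccc1
Why: Williamson benzylation masks the phenol of the bromide so that only the other phenol can couple in step 30.

Step 30
Reactants: 50 2-(benzyloxy)-5-bromo-1,3-dimethoxybenzene; 51 2,4,6-trimethoxyphenol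
Product: 52 2-(benzyloxy)-1,3-dimethoxy-5-(2,4,6-trimethoxyphenoxy)benzene (A–B benzyl ether)
Conditions: CuI (10 mol %), picolinic acid (20 mol %), K3PO4, DMSO, 100 °C, argon
Reagents that add atoms: none
Why: Ullmann diaryl ether synthesis with the CuI/picolinic acid system, which suits doubly ortho-substituted phenols and electron-rich aryl bromides, joins the hindered phenol oxygen of ring A to the unhindered bromine-bearing carbon that becomes carbon 1 of ring B.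

Step 31
Reactants: 52 A–B benzyl ether
Product: 53 2,6-dimethoxy-4-(2,4,6-trimethoxyphenoxy)phenol (A–B phenol)
Conditions: H2 (1 atm), Pd/C, EtOAc–MeOH, rt
Reagents that add atoms: none
Why: Hydrogenolysis of the benzyl ether frees the hydroxyl on carbon 4 of ring B without touching methyl or diaryl ethers.

Step 32
Reactants: 53 A–B phenol; 14 trichloroethylene
Product: 54 2-{[(E)-1,2-dichloroethenyl]oxy}-1,3-dimethoxy-5-(2,4,6-trimethoxyphenoxy)benzene
Conditions: K2CO3, DMF, 70 °C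
Reagents that add atoms: none
Why: Base-mediated vinylation of the phenol through dichloroacetylene formed in solution, as in step 9.

Step 33
Reactants: 54 A–B dichlorovinyl ether
Product: 57 2-(ethynyloxy)-1,3-dimethoxy-5-(2,4,6-trimethoxyphenoxy)benzene (A–B ynol ether), via chloroethynyl ether 55 (not isolated), via lithium acetylide 56 (not isolated)
Conditions: n-BuLi (2.1 equiv), THF, −78 to −40 °C; then MeOH, −78 °C
Reagents that add atoms: none
Why: Elimination followed by chlorine–lithium exchange and protonation, as in step 10; at −78 °C this outruns ortho-lithiation of the methoxy-flanked ring positions.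

Step 34
Reactants: 48 D–K cyclobutenone; 57 A–B ynol ether
Product: 62 5-(A–B aryloxy)-2,3-dimethoxy-4-(D–K aryloxy)phenol (A–K undecamer; 27 methyl ethers; free hydroxyl on carbon 3 of ring C), via vinylketene 58 (not isolated), via cyclobutenone adduct 59 (not isolated), via dienylketene 60 (not isolated), via cyclohexadienone 61 (not isolated)
Conditions: toluene, 80 then 110 °C, argon
Reagents that add atoms: none
Why: Danheiser-type benzannulation as in step 11, which here closes ring C and completes the undecamer skeleton with the ring A cap already on the ynol ether.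

Step 35
Reactants: 62 undecamer (27 methyl ethers; free hydroxyl on carbon 3 of ring C)
Product: 63 CNP0245174.0 (target; all 28 hydroxyls free)
Conditions: BBr3 (large excess), CH2Cl2, −78 °C to rt, argon; then H2O, 0 °C
Reagents that add atoms: none
Why: BBr3-mediated cleavage of aryl methyl ethers (Lewis acid activation of oxygen and bromide attack at methyl) should remove all 27 methyl groups while the diaryl ether bonds stay intact; exclusion of air protects the polyphenol.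

**Compound list**

1 | syringaldehyde (4-hydroxy-3,5-dimethoxybenzaldehyde) | COc1cc(C=O)cc(OC)c1O | starting material
2 | (3,4,5-trimethoxyphenyl)boronic acid | COc1cc(B(O)O)cc(OC)c1OC | starting material
3 | 3,5-dimethoxy-4-(3,4,5-trimethoxyphenoxy)benzaldehyde (J–K aldehyde) | O=Cc1cc(OC)c(c(OC)c1)Oc1cc(OC)c(OC)c(OC)c1 | intermediate
4 | 3,5-dimethoxy-4-(3,4,5-trimethoxyphenoxy)phenyl formate (not isolated) | O=COc1cc(OC)c(c(OC)c1)Oc1cc(OC)c(OC)c(OC)c1 | intermediate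
5 | 3,5-dimethoxy-4-(3,4,5-trimethoxyphenoxy)phenol (J–K phenol) | Oc1cc(OC)c(c(OC)c1)Oc1cc(OC)c(OC)c(OC)c1 | intermediate
6 | 3,4-dichlorocyclobut-3-ene-1,2-dione (squaric acid dichloride) | ClC1=C(Cl)C(=O)C1=O | starting material
7 | 3-chloro-4-methoxycyclobut-3-ene-1,2-dione | COC1=C(Cl)C(=O)C1=O | intermediate
8 | 3-methoxy-4-(J–K aryloxy)cyclobut-3-ene-1,2-dione | COC2=C(Oc1cc(OC)c(c(OC)c1)Oc1cc(OC)c(OC)c(OC)c1)C(=O)C2=O | intermediate
9 | racemic 4-hydroxy-3-methoxy-2-(J–K aryloxy)cyclobut-2-en-1-one | COC2=C(Oc1cc(OC)c(c(OC)c1)Oc1cc(OC)c(OC)c(OC)c1)C(=O)C2O | intermediate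
10 | racemic 3,4-dimethoxy-2-(J–K aryloxy)cyclobut-2-en-1-one | COC2=C(Oc1cc(OC)c(c(OC)c1)Oc1cc(OC)c(OC)c(OC)c1)C(=O)C2OC | intermediate
11 | 2,6-dimethoxy-1,4-benzoquinone | COC1=CC(=O)C=C(OC)C1=O | starting material
12 | 2,6-dimethoxybenzene-1,4-diol | COc1cc(O)cc(OC)c1O | intermediate
13 | 4-(benzyloxy)-2,6-dimethoxyphenol | COc1cc(OCc2ccccc2)cc(OC)c1O | intermediate
14 | trichloroethylene | ClC=C(Cl)Cl | starting material
15 | 5-(benzyloxy)-2-{[(E)-1,2-dichloroethenyl]oxy}-1,3-dimethoxybenzene | Cl/C=C(/Cl)Oc1c(OC)cc(OCc2ccccc2)cc1OC | intermediate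
16 | 5-(benzyloxy)-2-[(chloroethynyl)oxy]-1,3-dimethoxybenzene (not isolated) | ClC#COc1c(OC)cc(OCc2ccccc2)cc1OC | intermediate
17 | lithium 2-[4-(benzyloxy)-2,6-dimethoxyphenoxy]ethynide (not isolated) | [Li]C#COc1c(OC)cc(OCc2ccccc2)cc1OC | intermediate
18 | 5-(benzyloxy)-2-(ethynyloxy)-1,3-dimethoxybenzene (ring H ynol ether) | C#COc1c(OC)cc(OCc2ccccc2)cc1OC | intermediate
19 | (Z)-3,4-dimethoxy-2-(J–K aryloxy)buta-1,3-dien-1-one (vinylketene; not isolated) | O=C=C(Oc1cc(OC)c(c(OC)c1)Oc1cc(OC)c(OC)c(OC)c1)/C(OC)=C/OC | intermediate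
20 | racemic 3-(ring H aryloxy)-4-[(Z)-1,2-dimethoxyethenyl]-4-(J–K aryloxy)cyclobut-2-en-1-one (not isolated) | O=C2C=C(Oc1c(OC)cc(OCc3ccccc3)cc1OC)C2(Oc1cc(OC)c(c(OC)c1)Oc1cc(OC)c(OC)c(OC)c1)/C(OC)=C/OC | intermediate
21 | (3Z,5Z)-3-(ring H aryloxy)-5,6-dimethoxy-4-(J–K aryloxy)hexa-1,3,5-trien-1-one (dienylketene; not isolated) | O=C=C/C(Oc1c(OC)cc(OCc2ccccc2)cc1OC)=C(Oc1cc(OC)c(c(OC)c1)Oc1cc(OC)c(OC)c(OC)c1)\C(OC)=C\OC | intermediate
22 | racemic 3-(ring H aryloxy)-5,6-dimethoxy-4-(J–K aryloxy)cyclohexa-2,4-dien-1-one (not isolated) | O=C2C=C(Oc1c(OC)cc(OCc3ccccc3)cc1OC)C(Oc1cc(OC)c(c(OC)c1)Oc1cc(OC)c(OC)c(OC)c1)=C(OC)C2OC | intermediate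
23 | 5-(ring H aryloxy)-2,3-dimethoxy-4-(J–K aryloxy)phenol (H–I–J–K tetramer, free hydroxyl on carbon 3 of ring I) | c1ccccc1COc1cc(OC)c(c(OC)c1)Oc1cc(O)c(OC)c(OC)c1Oc1cc(OC)c(c(OC)c1)Oc1cc(OC)c(OC)c(OC)c1 | intermediate
24 | benzyl H–K aryl ether | c1ccccc1COc1cc(OC)c(c(OC)c1)Oc1cc(OC)c(OC)c(OC)c1Oc1cc(OC)c(c(OC)c1)Oc1cc(OC)c(OC)c(OC)c1 | intermediate
25 | H–K phenol | Oc1cc(OC)c(c(OC)c1)Oc1cc(OC)c(OC)c(OC)c1Oc1cc(OC)c(c(OC)c1)Oc1cc(OC)c(OC)c(OC)c1 | intermediate
26 | 3-methoxy-4-(H–K aryloxy)cyclobut-3-ene-1,2-dione | COC2=C(Oc1cc(OC)c(c(OC)c1)Oc1cc(OC)c(OC)c(OC)c1Oc1cc(OC)c(c(OC)c1)Oc1cc(OC)c(OC)c(OC)c1)C(=O)C2=O | intermediate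
27 | racemic 4-hydroxy-3-methoxy-2-(H–K aryloxy)cyclobut-2-en-1-one | COC2=C(Oc1cc(OC)c(c(OC)c1)Oc1cc(OC)c(OC)c(OC)c1Oc1cc(OC)c(c(OC)c1)Oc1cc(OC)c(OC)c(OC)c1)C(=O)C2O | intermediate
28 | racemic 3,4-dimethoxy-2-(H–K aryloxy)cyclobut-2-en-1-one | COC2=C(Oc1cc(OC)c(c(OC)c1)Oc1cc(OC)c(OC)c(OC)c1Oc1cc(OC)c(c(OC)c1)Oc1cc(OC)c(OC)c(OC)c1)C(=O)C2OC | intermediate
29 | (Z)-3,4-dimethoxy-2-(H–K aryloxy)buta-1,3-dien-1-one (vinylketene; not isolated) | O=C=C(Oc1cc(OC)c(c(OC)c1)Oc1cc(OC)c(OC)c(OC)c1Oc1cc(OC)c(c(OC)c1)Oc1cc(OC)c(OC)c(OC)c1)/C(OC)=C/OC | intermediate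
30 | racemic 3-(ring H aryloxy)-4-[(Z)-1,2-dimethoxyethenyl]-4-(H–K aryloxy)cyclobut-2-en-1-one (not isolated) | O=C2C=C(Oc1c(OC)cc(OCc3ccccc3)cc1OC)C2(Oc1cc(OC)c(c(OC)c1)Oc1cc(OC)c(OC)c(OC)c1Oc1cc(OC)c(c(OC)c1)Oc1cc(OC)c(OC)c(OC)c1)/C(OC)=C/OC | intermediate
31 | (3Z,5Z)-3-(ring H aryloxy)-5,6-dimethoxy-4-(H–K aryloxy)hexa-1,3,5-trien-1-one (dienylketene; not isolated) | O=C=C/C(Oc1c(OC)cc(OCc2ccccc2)cc1OC)=C(Oc1cc(OC)c(c(OC)c1)Oc1cc(OC)c(OC)c(OC)c1Oc1cc(OC)c(c(OC)c1)Oc1cc(OC)c(OC)c(OC)c1)\C(OC)=C\OC | intermediate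
32 | racemic 3-(ring H aryloxy)-5,6-dimethoxy-4-(H–K aryloxy)cyclohexa-2,4-dien-1-one (not isolated) | O=C2C=C(Oc1c(OC)cc(OCc3ccccc3)cc1OC)C(Oc1cc(OC)c(c(OC)c1)Oc1cc(OC)c(OC)c(OC)c1Oc1cc(OC)c(c(OC)c1)Oc1cc(OC)c(OC)c(OC)c1)=C(OC)C2OC | intermediate
33 | 5-(ring H aryloxy)-2,3-dimethoxy-4-(H–K aryloxy)phenol (F–K hexamer, free hydroxyl on carbon 3 of ring G) | c1ccccc1COc1cc(OC)c(c(OC)c1)Oc1cc(O)c(OC)c(OC)c1Oc1cc(OC)c(c(OC)c1)Oc1cc(OC)c(OC)c(OC)c1Oc1cc(OC)c(c(OC)c1)Oc1cc(OC)c(OC)c(OC)c1 | intermediate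
34 | benzyl F–K aryl ether | c1ccccc1COc1cc(OC)c(c(OC)c1)Oc1cc(OC)c(OC)c(OC)c1Oc1cc(OC)c(c(OC)c1)Oc1cc(OC)c(OC)c(OC)c1Oc1cc(OC)c(c(OC)c1)Oc1cc(OC)c(OC)c(OC)c1 | intermediate
35 | F–K phenol | Oc1cc(OC)c(c(OC)c1)Oc1cc(OC)c(OC)c(OC)c1Oc1cc(OC)c(c(OC)c1)Oc1cc(OC)c(OC)c(OC)c1Oc1cc(OC)c(c(OC)c1)Oc1cc(OC)c(OC)c(OC)c1 | intermediate
36 | 3-methoxy-4-(F–K aryloxy)cyclobut-3-ene-1,2-dione | COC2=C(Oc1cc(OC)c(c(OC)c1)Oc1cc(OC)c(OC)c(OC)c1Oc1cc(OC)c(c(OC)c1)Oc1cc(OC)c(OC)c(OC)c1Oc1cc(OC)c(c(OC)c1)Oc1cc(OC)c(OC)c(OC)c1)C(=O)C2=O | intermediate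
37 | racemic 4-hydroxy-3-methoxy-2-(F–K aryloxy)cyclobut-2-en-1-one | COC2=C(Oc1cc(OC)c(c(OC)c1)Oc1cc(OC)c(OC)c(OC)c1Oc1cc(OC)c(c(OC)c1)Oc1cc(OC)c(OC)c(OC)c1Oc1cc(OC)c(c(OC)c1)Oc1cc(OC)c(OC)c(OC)c1)C(=O)C2O | intermediate
38 | racemic 3,4-dimethoxy-2-(F–K aryloxy)cyclobut-2-en-1-one | COC2=C(Oc1cc(OC)c(c(OC)c1)Oc1cc(OC)c(OC)c(OC)c1Oc1cc(OC)c(c(OC)c1)Oc1cc(OC)c(OC)c(OC)c1Oc1cc(OC)c(c(OC)c1)Oc1cc(OC)c(OC)c(OC)c1)C(=O)C2OC | intermediate
39 | (Z)-3,4-dimethoxy-2-(F–K aryloxy)buta-1,3-dien-1-one (vinylketene; not isolated) | O=C=C(Oc1cc(OC)c(c(OC)c1)Oc1cc(OC)c(OC)c(OC)c1Oc1cc(OC)c(c(OC)c1)Oc1cc(OC)c(OC)c(OC)c1Oc1cc(OC)c(c(OC)c1)Oc1cc(OC)c(OC)c(OC)c1)/C(OC)=C/OC | intermediate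
40 | racemic 3-(ring H aryloxy)-4-[(Z)-1,2-dimethoxyethenyl]-4-(F–K aryloxy)cyclobut-2-en-1-one (not isolated) | O=C2C=C(Oc1c(OC)cc(OCc3ccccc3)cc1OC)C2(Oc1cc(OC)c(c(OC)c1)Oc1cc(OC)c(OC)c(OC)c1Oc1cc(OC)c(c(OC)c1)Oc1cc(OC)c(OC)c(OC)c1Oc1cc(OC)c(c(OC)c1)Oc1cc(OC)c(OC)c(OC)c1)/C(OC)=C/OC | intermediate
41 | (3Z,5Z)-3-(ring H aryloxy)-5,6-dimethoxy-4-(F–K aryloxy)hexa-1,3,5-trien-1-one (dienylketene; not isolated) | O=C=C/C(Oc1c(OC)cc(OCc2ccccc2)cc1OC)=C(Oc1cc(OC)c(c(OC)c1)Oc1cc(OC)c(OC)c(OC)c1Oc1cc(OC)c(c(OC)c1)Oc1cc(OC)c(OC)c(OC)c1Oc1cc(OC)c(c(OC)c1)Oc1cc(OC)c(OC)c(OC)c1)\C(OC)=C\OC | intermediate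
42 | racemic 3-(ring H aryloxy)-5,6-dimethoxy-4-(F–K aryloxy)cyclohexa-2,4-dien-1-one (not isolated) | O=C2C=C(Oc1c(OC)cc(OCc3ccccc3)cc1OC)C(Oc1cc(OC)c(c(OC)c1)Oc1cc(OC)c(OC)c(OC)c1Oc1cc(OC)c(c(OC)c1)Oc1cc(OC)c(OC)c(OC)c1Oc1cc(OC)c(c(OC)c1)Oc1cc(OC)c(OC)c(OC)c1)=C(OC)C2OC | intermediate
43 | 5-(ring H aryloxy)-2,3-dimethoxy-4-(F–K aryloxy)phenol (D–K octamer, free hydroxyl on carbon 3 of ring E) | c1ccccc1COc1cc(OC)c(c(OC)c1)Oc1cc(O)c(OC)c(OC)c1Oc1cc(OC)c(c(OC)c1)Oc1cc(OC)c(OC)c(OC)c1Oc1cc(OC)c(c(OC)c1)Oc1cc(OC)c(OC)c(OC)c1Oc1cc(OC)c(c(OC)c1)Oc1cc(OC)c(OC)c(OC)c1 | intermediate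
44 | benzyl D–K aryl ether | c1ccccc1COc1cc(OC)c(c(OC)c1)Oc1cc(OC)c(OC)c(OC)c1Oc1cc(OC)c(c(OC)c1)Oc1cc(OC)c(OC)c(OC)c1Oc1cc(OC)c(c(OC)c1)Oc1cc(OC)c(OC)c(OC)c1Oc1cc(OC)c(c(OC)c1)Oc1cc(OC)c(OC)c(OC)c1 | intermediate
45 | D–K phenol | Oc1cc(OC)c(c(OC)c1)Oc1cc(OC)c(OC)c(OC)c1Oc1cc(OC)c(c(OC)c1)Oc1cc(OC)c(OC)c(OC)c1Oc1cc(OC)c(c(OC)c1)Oc1cc(OC)c(OC)c(OC)c1Oc1cc(OC)c(c(OC)c1)Oc1cc(OC)c(OC)c(OC)c1 | intermediate
46 | 3-methoxy-4-(D–K aryloxy)cyclobut-3-ene-1,2-dione | COC2=C(Oc1cc(OC)c(c(OC)c1)Oc1cc(OC)c(OC)c(OC)c1Oc1cc(OC)c(c(OC)c1)Oc1cc(OC)c(OC)c(OC)c1Oc1cc(OC)c(c(OC)c1)Oc1cc(OC)c(OC)c(OC)c1Oc1cc(OC)c(c(OC)c1)Oc1cc(OC)c(OC)c(OC)c1)C(=O)C2=O | intermediate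
47 | racemic 4-hydroxy-3-methoxy-2-(D–K aryloxy)cyclobut-2-en-1-one | COC2=C(Oc1cc(OC)c(c(OC)c1)Oc1cc(OC)c(OC)c(OC)c1Oc1cc(OC)c(c(OC)c1)Oc1cc(OC)c(OC)c(OC)c1Oc1cc(OC)c(c(OC)c1)Oc1cc(OC)c(OC)c(OC)c1Oc1cc(OC)c(c(OC)c1)Oc1cc(OC)c(OC)c(OC)c1)C(=O)C2O | intermediate
48 | racemic 3,4-dimethoxy-2-(D–K aryloxy)cyclobut-2-en-1-one | COC2=C(Oc1cc(OC)c(c(OC)c1)Oc1cc(OC)c(OC)c(OC)c1Oc1cc(OC)c(c(OC)c1)Oc1cc(OC)c(OC)c(OC)c1Oc1cc(OC)c(c(OC)c1)Oc1cc(OC)c(OC)c(OC)c1Oc1cc(OC)c(c(OC)c1)Oc1cc(OC)c(OC)c(OC)c1)C(=O)C2OC | intermediate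
49 | 4-bromo-2,6-dimethoxyphenol | COc1cc(Br)cc(OC)c1O | starting material
50 | 2-(benzyloxy)-5-bromo-1,3-dimethoxybenzene | COc1cc(Br)cc(OC)c1OCc1ccccc1 | intermediate
51 | 2,4,6-trimethoxyphenol | COc1cc(OC)c(O)c(OC)c1 | starting material
52 | 2-(benzyloxy)-1,3-dimethoxy-5-(2,4,6-trimethoxyphenoxy)benzene (A–B benzyl ether) | COc1cc(OC)c(c(OC)c1)Oc1cc(OC)c(c(OC)c1)OCc1ccccc1 | intermediate
53 | 2,6-dimethoxy-4-(2,4,6-trimethoxyphenoxy)phenol (A–B phenol) | COc1cc(OC)c(c(OC)c1)Oc1cc(OC)c(c(OC)c1)O | intermediate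
54 | 2-{[(E)-1,2-dichloroethenyl]oxy}-1,3-dimethoxy-5-(2,4,6-trimethoxyphenoxy)benzene | COc1cc(OC)c(c(OC)c1)Oc1cc(OC)c(c(OC)c1)O/C(Cl)=C\Cl | intermediate
55 | 2-[(chloroethynyl)oxy]-1,3-dimethoxy-5-(2,4,6-trimethoxyphenoxy)benzene (not isolated) | COc1cc(OC)c(c(OC)c1)Oc1cc(OC)c(c(OC)c1)OC#CCl | intermediate
56 | lithium 2-(A–B aryloxy)ethynide (not isolated) | COc1cc(OC)c(c(OC)c1)Oc1cc(OC)c(c(OC)c1)OC#C[Li] | intermediate
57 | 2-(ethynyloxy)-1,3-dimethoxy-5-(2,4,6-trimethoxyphenoxy)benzene (A–B ynol ether) | COc1cc(OC)c(c(OC)c1)Oc1cc(OC)c(c(OC)c1)OC#C | intermediate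
58 | (Z)-3,4-dimethoxy-2-(D–K aryloxy)buta-1,3-dien-1-one (vinylketene; not isolated) | O=C=C(Oc1cc(OC)c(c(OC)c1)Oc1cc(OC)c(OC)c(OC)c1Oc1cc(OC)c(c(OC)c1)Oc1cc(OC)c(OC)c(OC)c1Oc1cc(OC)c(c(OC)c1)Oc1cc(OC)c(OC)c(OC)c1Oc1cc(OC)c(c(OC)c1)Oc1cc(OC)c(OC)c(OC)c1)/C(OC)=C/OC | intermediate
59 | racemic 3-(A–B aryloxy)-4-[(Z)-1,2-dimethoxyethenyl]-4-(D–K aryloxy)cyclobut-2-en-1-one (not isolated) | O=C2C=C(Oc1c(OC)cc(Oc3c(OC)cc(OC)cc3OC)cc1OC)C2(Oc1cc(OC)c(c(OC)c1)Oc1cc(OC)c(OC)c(OC)c1Oc1cc(OC)c(c(OC)c1)Oc1cc(OC)c(OC)c(OC)c1Oc1cc(OC)c(c(OC)c1)Oc1cc(OC)c(OC)c(OC)c1Oc1cc(OC)c(c(OC)c1)Oc1cc(OC)c(OC)c(OC)c1)/C(OC)=C/OC | intermediate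
60 | (3Z,5Z)-3-(A–B aryloxy)-5,6-dimethoxy-4-(D–K aryloxy)hexa-1,3,5-trien-1-one (dienylketene; not isolated) | O=C=C/C(Oc1c(OC)cc(Oc2c(OC)cc(OC)cc2OC)cc1OC)=C(Oc1cc(OC)c(c(OC)c1)Oc1cc(OC)c(OC)c(OC)c1Oc1cc(OC)c(c(OC)c1)Oc1cc(OC)c(OC)c(OC)c1Oc1cc(OC)c(c(OC)c1)Oc1cc(OC)c(OC)c(OC)c1Oc1cc(OC)c(c(OC)c1)Oc1cc(OC)c(OC)c(OC)c1)\C(OC)=C\OC | intermediate
61 | racemic 3-(A–B aryloxy)-5,6-dimethoxy-4-(D–K aryloxy)cyclohexa-2,4-dien-1-one (not isolated) | O=C2C=C(Oc1c(OC)cc(Oc3c(OC)cc(OC)cc3OC)cc1OC)C(Oc1cc(OC)c(c(OC)c1)Oc1cc(OC)c(OC)c(OC)c1Oc1cc(OC)c(c(OC)c1)Oc1cc(OC)c(OC)c(OC)c1Oc1cc(OC)c(c(OC)c1)Oc1cc(OC)c(OC)c(OC)c1Oc1cc(OC)c(c(OC)c1)Oc1cc(OC)c(OC)c(OC)c1)=C(OC)C2OC | intermediate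
62 | 5-(A–B aryloxy)-2,3-dimethoxy-4-(D–K aryloxy)phenol (A–K undecamer, 27 methyl ethers, free hydroxyl on carbon 3 of ring C) | COc1cc(OC)c(c(OC)c1)Oc1cc(OC)c(c(OC)c1)Oc1cc(O)c(OC)c(OC)c1Oc1cc(OC)c(c(OC)c1)Oc1cc(OC)c(OC)c(OC)c1Oc1cc(OC)c(c(OC)c1)Oc1cc(OC)c(OC)c(OC)c1Oc1cc(OC)c(c(OC)c1)Oc1cc(OC)c(OC)c(OC)c1Oc1cc(OC)c(c(OC)c1)Oc1cc(OC)c(OC)c(OC)c1 | intermediate
63 | CNP0245174.0 | Oc1cc(O)c(Oc2cc(O)c(Oc3cc(O)c(O)c(O)c3Oc3cc(O)c(Oc4cc(O)c(O)c(O)c4Oc4cc(O)c(Oc5cc(O)c(O)c(O)c5Oc5cc(O)c(Oc6cc(O)c(O)c(O)c6Oc6cc(O)c(Oc7cc(O)c(O)c(O)c7)c(O)c6)c(O)c5)c(O)c4)c(O)c3)c(O)c2)c(O)c1 | target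

**Step count and risks**

Total: 35 steps. Longest linear sequence: 25 steps (1, 2, 4–6, 11–28, 34, 35).

Steps most likely to fail:

1. Step 11 (and its repeats 17, 23, 34). The terminal aryl ethynyl ether may oligomerise on heating, or the electron-rich vinylketene may dimerise or acylate the newly formed phenol faster than it is trapped in the [2+2] event. Fallback, setting out from 15 and coming back at 23: the acetylide 17 made from 15 with n-BuLi is quenched with Me3SiCl instead of methanol to give the storable {[4-(benzyloxy)-2,6-dimethoxyphenoxy]ethynyl}trimethylsilane F1. Heating F1 with 10 in toluene should run through the same vinylketene 19, then the silylated cyclobutenone adduct F2, the silylated dienylketene F3 and the silylated cyclohexadienone F4 to the ring-I-silylated tetramer phenol F5, with silicon reinforcing the polarity of the alkyne. Ipso-protodesilylation of the electron-rich ring with CF3CO2H in CH2Cl2 at 0 °C, followed by aqueous work-up, then gives 23.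

2. Step 5 (and its repeats 15, 21, 27). Hydride may be delivered to the other carbonyl, or may displace aryloxide by conjugate addition, which would erode the regiochemical purity on which the substitution pattern of ring I depends. Fallback, setting out from 5 and 6 and coming back at 9: two equivalents of phenol 5 are condensed with dichloride 6 (i-Pr2NEt, CH2Cl2), through the 3-chloro-4-(J–K aryloxy)cyclobut-3-ene-1,2-dione F6, to the symmetrical 3,4-bis(J–K aryloxy)cyclobut-3-ene-1,2-dione F7. Its two carbonyls are equivalent, so LiAlH(Ot-Bu)3 can give only the racemic 4-hydroxy-2,3-bis(J–K aryloxy)cyclobut-2-en-1-one F8. Methanol with a catalytic amount of Et3N at 0 °C then exchanges only the aryloxy group on ring carbon 3, the vinylogous ester position, by addition–elimination, which gives 9 and returns one equivalent of 5.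

3. Step 35. Cleavage of 27 methyl ethers may stop short, and the free polyphenol may oxidise in air during isolation, leaving an inseparable mixture. Fallback, setting out from 62 and coming back at 63: the crude product of the BBr3 reaction is not isolated as the free polyphenol but acetylated at once (Ac2O, pyridine, DMAP) to the octacosaacetate of the target F9. This is stable to air and silica, can be purified and checked for residual methyl ethers, and is then cleaved by acid-catalysed methanolysis (HCl, degassed MeOH, rt) to 63.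

**Further compounds**

F1 | step 11 | {[4-(benzyloxy)-2,6-dimethoxyphenoxy]ethynyl}trimethylsilane | C[Si](C)(C)C#COc1c(OC)cc(OCc2ccccc2)cc1OC
F2 | step 11 | racemic 3-(ring H aryloxy)-4-[(Z)-1,2-dimethoxyethenyl]-4-(J–K aryloxy)-2-(trimethylsilyl)cyclobut-2-en-1-one | O=C2C([Si](C)(C)C)=C(Oc1c(OC)cc(OCc3ccccc3)cc1OC)C2(Oc1cc(OC)c(c(OC)c1)Oc1cc(OC)c(OC)c(OC)c1)/C(OC)=C/OC
F3 | step 11 | (3Z,5Z)-3-(ring H aryloxy)-5,6-dimethoxy-4-(J–K aryloxy)-2-(trimethylsilyl)hexa-1,3,5-trien-1-one | O=C=C([Si](C)(C)C)/C(Oc1c(OC)cc(OCc2ccccc2)cc1OC)=C(Oc1cc(OC)c(c(OC)c1)Oc1cc(OC)c(OC)c(OC)c1)\C(OC)=C\OC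
F4 | step 11 | racemic 3-(ring H aryloxy)-5,6-dimethoxy-4-(J–K aryloxy)-2-(trimethylsilyl)cyclohexa-2,4-dien-1-one | O=C2C([Si](C)(C)C)=C(Oc1c(OC)cc(OCc3ccccc3)cc1OC)C(Oc1cc(OC)c(c(OC)c1)Oc1cc(OC)c(OC)c(OC)c1)=C(OC)C2OC
F5 | step 11 | 3-(ring H aryloxy)-5,6-dimethoxy-4-(J–K aryloxy)-2-(trimethylsilyl)phenol | c1ccccc1COc1cc(OC)c(c(OC)c1)Oc1c([Si](C)(C)C)c(O)c(OC)c(OC)c1Oc1cc(OC)c(c(OC)c1)Oc1cc(OC)c(OC)c(OC)c1
F6 | step 5 | 3-chloro-4-(J–K aryloxy)cyclobut-3-ene-1,2-dione | ClC2=C(Oc1cc(OC)c(c(OC)c1)Oc1cc(OC)c(OC)c(OC)c1)C(=O)C2=O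
F7 | step 5 | 3,4-bis(J–K aryloxy)cyclobut-3-ene-1,2-dione | O=C2C(=O)C(Oc1cc(OC)c(c(OC)c1)Oc1cc(OC)c(OC)c(OC)c1)=C2Oc1cc(OC)c(c(OC)c1)Oc1cc(OC)c(OC)c(OC)c1
F8 | step 5 | racemic 4-hydroxy-2,3-bis(J–K aryloxy)cyclobut-2-en-1-one | O=C2C(Oc1cc(OC)c(c(OC)c1)Oc1cc(OC)c(OC)c(OC)c1)=C(Oc1cc(OC)c(c(OC)c1)Oc1cc(OC)c(OC)c(OC)c1)C2O
F9 | step 35 | octacosaacetate of CNP0245174.0 (every hydroxyl as its acetate) | CC(=O)Oc1cc(OC(C)=O)c(c(OC(C)=O)c1)Oc1cc(OC(C)=O)c(c(OC(C)=O)c1)Oc1cc(OC(C)=O)c(OC(C)=O)c(OC(C)=O)c1Oc1cc(OC(C)=O)c(c(OC(C)=O)c1)Oc1cc(OC(C)=O)c(OC(C)=O)c(OC(C)=O)c1Oc1cc(OC(C)=O)c(c(OC(C)=O)c1)Oc1cc(OC(C)=O)c(OC(C)=O)c(OC(C)=O)c1Oc1cc(OC(C)=O)c(c(OC(C)=O)c1)Oc1cc(OC(C)=O)c(OC(C)=O)c(OC(C)=O)c1Oc1cc(OC(C)=O)c(c(OC(C)=O)c1)Oc1cc(OC(C)=O)c(OC(C)=O)c(OC(C)=O)c1
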